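**Early balance.** At early times the epsilon readings show little loss: target and starting material together read 97.0% of the charge at 0.417 d and 100% at 0.833 d, and each reading carries a scatter of 2 percentage points. Later the sum sinks, from 92.0% at 2.00 d to 74.0% at 5.00 d. In the theta flask, with far more starting material, target stays at a few percent. My reading is that target meets starting material and each meeting removes one of each.

| flask | starting material | second substrate | free enzyme | remark | time |
|---|---|---|---|---|---|
| epsilon | 0.045 M | 0.132 M | 2.3 µM | run made earlier |  |
| theta | 0.64 M | 0.132 M | 2.3 µM | run made earlier |  |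
| south-west | 0.030 M | 0.132 M | 2.3 µM |  | 5.0 d |
| east | 0.060 M | 0.132 M | 2.3 µM |  | 5.0 d |
| north | 0.12 M | 0.132 M | 2.3 µM |  | 5.0 d |
| north-west | 0.20 M | 0.132 M | 2.3 µM |  | 5.0 d |
| west | 0.40 M | 0.132 M | 2.3 µM |  | 5.0 d |

| run | time / d | target / % | starting material / % |
|---|---|---|---|
| epsilon | 0.417 | 9 | 88 |
| epsilon | 0.833 | 18 | 82 |
| epsilon | 2.00 | 40 | 52 |
| epsilon | 5.00 | 56 | 18 |
| theta | 0.625 | 3 | 98 |
| theta | 1.67 | 4 | 90 |
| theta | 3.00 | 5 | 77 |
| theta | 5.00 | 2 | 72 |

(standard deviation of a reading: 2 percentage points)

* [target] at the end for south-west, east, north, north-west, west, in this order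
* how the row runs (falls all the way / rises all the way / rises, then falls / hardly changes / falls, then rises)

- "hardly changes" means that all values lie within two and a half points (for a concentration: within two and a half percent of the largest)

**Two times.** At a held concentration of starting material, target then decays pseudo-first-order. Its half-life is a fixed amount divided by that concentration. I call this amount the half-exposure, 252 M·min: the concentration of starting material times the time in which target halves, read from the last leg of epsilon using mean levels. You hold the resulting half-life against the run, 5.0 d, which target has to survive. At its charge, south-west gives 5.82 d, longer than the run, and west gives 0.437 d, shorter than the run. So I expect the row to rise with charge at the low end, then fall.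

**The forecast.** It gives 0.019 M, 0.031 M, 0.039 M, 0.036 M, 0.024 M, so rises, then falls, on the ground that “target is probably consumed by starting material”.

**The flask.** It gives 0.0207 M, 0.0311 M, 0.0352 M, 0.0290 M, 0.0145 M, so rises, then falls, turning at 0.11 M.

    starting material + free enzyme ⇌ first complex (K = 3.60 M⁻¹, k = 1.10 × 10⁵ M⁻¹ h⁻¹)
    first complex ⇌ loaded enzyme + first product (K = 0.200 M, k = 2500 h⁻¹)
    second substrate + loaded enzyme ⇌ second complex (K = 18.0 M⁻¹, k = 1.40 × 10⁶ M⁻¹ h⁻¹)
    second complex → free enzyme + target (k = 900 h⁻¹)
    starting material + target → side product (k = 0.150 M⁻¹ h⁻¹)

**Two ends.** In south-west at 1.55 d, target is made 8.53 times faster than it is used up. Its half-life by the side-product step then stands at 11 d, longer than the run. The half-exposure, applied to the starting material left at the end, gives target a half-life of 41.9 d in south-west and 0.740 d in west.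

The earlier runs and the new flask come from a simulation for an exercise; noise was put on by code.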